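The hexasubstituted central benzene ring is assembled last instead of being arylated. Its atoms C1(O), C2(6-methoxyindol-3-yl), C3(O) and C4(O) are the four carbons of a squarate, and C5(5-oxygenated indol-3-yl)–C6(O) is a 1-indolyl-2-methoxyvinyl unit. This pattern of four ring oxygens around two para indoles is the feature the key step exploits. The precursor is a 4-alkenyl-3,4-dimethoxy-2-indolylcyclobutenone. On heating, its C1–C4 bond opens to a dienylketene, and the ketene carbon closes onto the CH(OMe) terminus, so one operation makes the C1–C6 bond and the aromatic ring with all six substituents in place. One O-methylation and two deprotection steps follow.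

Key step: step 8

Assumption: both aryl–indolyl axes are taken to rotate freely at room temperature, so the target is treated as achiral, as its SMILES shows. "Indole A" is the 6-methoxyindole unit and "indole B" is the 5-oxygenated one.

Step 1
Reactants: 1 6-methoxyindole
Product: 3 3-iodo-6-methoxy-1-tosylindole, via 3-iodo-6-methoxyindole 2 (not isolated)
Conditions: I2, KOH (excess), DMF, rt; then TsCl, 0 °C to rt, same flask
Reagents that add atoms: iodine, [I][I]; p-toluenesulfonyl chloride, Cc1ccc(S(=O)(=O)Cl)cc1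
Why: Electrophilic iodination of the potassium indolide goes to C3, the most nucleophilic ring position, and the light- and air-sensitive 2 is N-sulfonylated in the same flask, which stabilises the iodide and later tempers the donor strength of indole A (aromatic halogenation followed by N-sulfonylation).

Step 2
Reactants: 3 3-iodo-6-methoxy-1-tosylindole; 4 dimethyl squarate
Product: 6 4-hydroxy-2,3-dimethoxy-4-(6-methoxy-1-tosylindol-3-yl)cyclobut-2-en-1-one (racemic), via 6-methoxy-1-tosylindol-3-ylmagnesium chloride 5 (not isolated)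
Conditions: iPrMgCl·LiCl, THF, −20 °C; cannulated into 4 (excess), THF, −78 to −20 °C; sat. aq NH4Cl
Reagents that add atoms: isopropylmagnesium chloride, CC(C)[Mg]Cl (magnesium and chlorine of 5 only)
Why: Iodine–magnesium exchange gives a 3-indolyl Grignard reagent that, unlike its lithium analogue, does not migrate to C2, and inverse addition to excess squarate limits the reaction to one 1,2-carbonyl addition at either of two equivalent carbonyls, so the new quaternary carbinol centre is racemic.

Step 3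
Reactants: 6 4-hydroxy-2,3-dimethoxy-4-(6-methoxy-1-tosylindol-3-yl)cyclobut-2-en-1-one
Product: 7 3-methoxy-4-(6-methoxy-1-tosylindol-3-yl)cyclobut-3-ene-1,2-dione
Conditions: cat. conc. HCl, CH2Cl2, rt
Reagents that add atoms: none
Why: Acid ionises the tertiary carbinol, water returns at the methoxy-bearing end of the allyl cation and the hemiketal loses methanol, which is the standard acid-catalysed conversion of squarate adducts into 3-substituted 4-alkoxycyclobutenediones and removes the stereocentre.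

Step 4
Reactants: 8 5-benzyloxyindole-3-carboxaldehyde
Product: 9 5-benzyloxy-1-(triisopropylsilyl)indole-3-carboxaldehyde
Conditions: NaH, THF, 0 °C; iPr3SiCl, 0 °C to rt
Reagents that add atoms: triisopropylsilyl chloride, CC(C)[Si](Cl)(C(C)C)C(C)C
Why: N-Silylation of the sodium indolide is routine, and the bulky silyl group later shields C2–H against organolithium bases without offering a directing or electrophilic site.

Step 5
Reactants: 9 5-benzyloxy-1-(triisopropylsilyl)indole-3-carboxaldehyde; 10 (methoxymethyl)triphenylphosphonium chloride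
Product: 12 5-benzyloxy-3-(2-methoxyvinyl)-1-(triisopropylsilyl)indole (E/Z mixture; E drawn), via methoxymethylidene ylide 11 (not isolated)
Conditions: 10, NaN(SiMe3)2 (slightly less than 10), THF, 0 °C; then 9, 0 °C to rt
Reagents that add atoms: none
Why: Wittig methoxymethylenation of an aryl aldehyde is reliable, the amide base avoids alkoxide attack on the N–Si bond, and the alkene geometry does not matter because the next step passes through sp3 and cationic carbon.

Step 6
Reactants: 12 5-benzyloxy-3-(2-methoxyvinyl)-1-(triisopropylsilyl)indole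
Product: 14 (Z)-5-benzyloxy-3-(1-bromo-2-methoxyvinyl)-1-(triisopropylsilyl)indole (Br cis to OMe), via vicinal dibromide 13 (not isolated)
Conditions: Br2 (1 equiv), CH2Cl2, −78 °C; then iPr2NEt, −78 °C to rt; amine-deactivated silica
Reagents that add atoms: bromine, BrBr
Why: Bromine adds to the enol ether, the most electron-rich C=C bond, and the alpha-bromo ether of 13 ionises to an oxocarbenium ion that gives up the proton on the bromine-bearing carbon to the amine (bromination–dehydrobromination of enol ethers), both isomers of 12 converging on the alkene that keeps the large indolyl group trans to OMe and hence Br cis to OMe.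

Step 7
Reactants: 14 (Z)-5-benzyloxy-3-(1-bromo-2-methoxyvinyl)-1-(triisopropylsilyl)indole; 7 3-methoxy-4-(6-methoxy-1-tosylindol-3-yl)cyclobut-3-ene-1,2-dione
Product: 17 4-[(Z)-1-(5-benzyloxy-1-triisopropylsilylindol-3-yl)-2-methoxyvinyl]-3,4-dimethoxy-2-(6-methoxy-1-tosylindol-3-yl)cyclobut-2-en-1-one (racemic), via alkenyllithium 15 (not isolated), via lithium alkoxide 16 (not isolated)
Conditions: t-BuLi (2 equiv), Et2O, −78 °C, short ageing; 7 in THF, −78 °C; MeOTf, −78 to 0 °C; aq NaHCO3
Reagents that add atoms: methyl trifluoromethanesulfonate, COS(=O)(=O)C(F)(F)F; tert-butyllithium, [Li]C(C)(C)C (lithium of 15 and 16 only)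
Why: Bromine–lithium exchange with retention, run in ether to slow inversion of the alpha-aryl carbanion, keeps Li cis to OMe so that anti loss of LiOMe is barred; 15 then adds 1,2 to the carbonyl flanked by the OMe-bearing carbon because the other carbonyl is a vinylogous ester and the N-tosyl group mutes the push of indole A, and alkoxide 16 is O-alkylated in the flask, the new quaternary centre being racemic.

Step 8
Reactants: 17 4-[(Z)-1-(5-benzyloxy-1-triisopropylsilylindol-3-yl)-2-methoxyvinyl]-3,4-dimethoxy-2-(6-methoxy-1-tosylindol-3-yl)cyclobut-2-en-1-one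
Product: 20 3-(5-benzyloxy-1-triisopropylsilylindol-3-yl)-2,4,5-trimethoxy-6-(6-methoxy-1-tosylindol-3-yl)phenol, via dienylketene 18 (not isolated), via cyclohexa-2,4-dienone 19 (not isolated)
Conditions: degassed toluene (dilute), reflux, Ar
Reagents that add atoms: none
Why: Heat opens the cyclobutenone of 17 by conrotatory 4π cleavage of the C1–C4 bond, and the donor OMe on C4 turns outward, as is the rule for 4-alkoxy- and 4-hydroxycyclobutenones, so the alkenyl group turns inward and lies next to the ketene in 18. The sp-hybridised, sterically slim ketene carbon C1 then bonds to the CH(OMe) terminus in a disrotatory 6π electrocyclisation, the only ring closure of the step, which forms the six-membered carbocycle as dienone 19. Enolisation of 19 to phenol 20 is irreversible and supplies the driving force. The closest known reaction type is the thermal ring expansion of squarate-derived 4-alkenylcyclobutenones to hydroquinone derivatives (Moore rearrangement family), including closures onto oxygen-bearing sp2 carbon. The one new stereocentre, the CH(OMe) carbon of 19, forms racemic under no control and vanishes on aromatisation, as do the quaternary centre and the alkene geometry of 17. The selectivity needed is torquoselectivity, secured by the C4 methoxy group (a ketene opened the wrong way can only reclose), while the substituent order is fixed by the connectivity of 17.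

Step 9
Reactants: 20 3-(5-benzyloxy-1-triisopropylsilylindol-3-yl)-2,4,5-trimethoxy-6-(6-methoxy-1-tosylindol-3-yl)phenol
Product: 21 3-[4-(5-benzyloxy-1-triisopropylsilylindol-3-yl)-2,3,5,6-tetramethoxyphenyl]-6-methoxy-1-tosylindole
Conditions: MeI, K2CO3, dry DMF, rt, Ar
Reagents that add atoms: iodomethane, CI
Why: Williamson-type O-methylation acts on the only acidic OH, and the dry aprotic medium keeps both nitrogen groups in place so that no indole nitrogen can be methylated.

Step 10
Reactants: 21 3-[4-(5-benzyloxy-1-triisopropylsilylindol-3-yl)-2,3,5,6-tetramethoxyphenyl]-6-methoxy-1-tosylindole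
Product: 23 5-benzyloxy-3-[2,3,5,6-tetramethoxy-4-(6-methoxy-1H-indol-3-yl)phenyl]-1H-indole, via N-desilylated tosylindole 22 (not isolated)
Conditions: Bu4NF (excess), THF, rt, then reflux
Reagents that add atoms: none
Why: Fluoride attacks silicon at room temperature and sulfonyl sulfur at reflux (fluoride-mediated N-desilylation and N-desulfonylation of indoles), so both nitrogen groups leave in one operation while benzyl and methyl ethers are inert.

Step 11
Reactants: 23 5-benzyloxy-3-[2,3,5,6-tetramethoxy-4-(6-methoxy-1H-indol-3-yl)phenyl]-1H-indole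
Product: 24 3-[2,3,5,6-tetramethoxy-4-(6-methoxy-1H-indol-3-yl)phenyl]-1H-indol-5-ol (CNP0234672.0)
Conditions: H2 (1 atm), Pd/C, EtOAc/MeOH, rt; handled under Ar
Reagents that add atoms: none
Why: Hydrogenolysis of the benzyl aryl ether under neutral conditions leaves indoles and methyl ethers untouched, and it is placed last because the 5-hydroxyindole is the most oxidation-prone compound of the route.

Compound list
1 | 6-methoxyindole | COc1ccc2cc[nH]c2c1 | starting material
2 | 3-iodo-6-methoxyindole | COc1ccc2c(I)c[nH]c2c1 | intermediate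
3 | 3-iodo-6-methoxy-1-tosylindole | COc1ccc2c(I)cn(S(=O)(=O)c3ccc(C)cc3)c2c1 | intermediate
4 | dimethyl squarate | COC1=C(OC)C(=O)C1=O | starting material
5 | 6-methoxy-1-tosylindol-3-ylmagnesium chloride | COc1ccc2c([Mg]Cl)cn(S(=O)(=O)c3ccc(C)cc3)c2c1 | intermediate
6 | 4-hydroxy-2,3-dimethoxy-4-(6-methoxy-1-tosylindol-3-yl)cyclobut-2-en-1-one, racemic | COC1=C(OC)C(O)(c2cn(S(=O)(=O)c3ccc(C)cc3)c3cc(OC)ccc23)C1=O | intermediate
7 | 3-methoxy-4-(6-methoxy-1-tosylindol-3-yl)cyclobut-3-ene-1,2-dione | COC1=C(c2cn(S(=O)(=O)c3ccc(C)cc3)c3cc(OC)ccc23)C(=O)C1=O | intermediate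
8 | 5-benzyloxyindole-3-carboxaldehyde | O=Cc1c[nH]c2ccc(OCc3ccccc3)cc12 | starting material
9 | 5-benzyloxy-1-(triisopropylsilyl)indole-3-carboxaldehyde | O=Cc1cn([Si](C(C)C)(C(C)C)C(C)C)c2ccc(OCc3ccccc3)cc12 | intermediate
10 | (methoxymethyl)triphenylphosphonium chloride | COC[P+](c1ccccc1)(c1ccccc1)c1ccccc1.[Cl-] | starting material
11 | (methoxymethylidene)triphenylphosphorane | COC=P(c1ccccc1)(c1ccccc1)c1ccccc1 | intermediate
12 | 5-benzyloxy-3-(2-methoxyvinyl)-1-(triisopropylsilyl)indole, E/Z mixture, E drawn | CO/C=C/c1cn([Si](C(C)C)(C(C)C)C(C)C)c2ccc(OCc3ccccc3)cc12 | intermediate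
13 | 5-benzyloxy-3-(1,2-dibromo-2-methoxyethyl)-1-(triisopropylsilyl)indole, mixture of racemic diastereomers | COC(Br)C(Br)c1cn([Si](C(C)C)(C(C)C)C(C)C)c2ccc(OCc3ccccc3)cc12 | intermediate
14 | (Z)-5-benzyloxy-3-(1-bromo-2-methoxyvinyl)-1-(triisopropylsilyl)indole, Br cis to OMe | CO/C=C(Br)/c1cn([Si](C(C)C)(C(C)C)C(C)C)c2ccc(OCc3ccccc3)cc12 | intermediate
15 | 1-(5-benzyloxy-1-triisopropylsilylindol-3-yl)-2-methoxyvinyllithium, Li cis to OMe | CO/C=C([Li])/c1cn([Si](C(C)C)(C(C)C)C(C)C)c2ccc(OCc3ccccc3)cc12 | intermediate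
16 | lithium alkoxide of the 1,2-adduct of 15 and 7, racemic | CO/C=C(/c1cn([Si](C(C)C)(C(C)C)C(C)C)c2ccc(OCc3ccccc3)cc12)C4([O-])C(OC)=C(c5cn(S(=O)(=O)c6ccc(C)cc6)c7cc(OC)ccc57)C4=O.[Li+] | intermediate
17 | 4-[(Z)-1-(5-benzyloxy-1-triisopropylsilylindol-3-yl)-2-methoxyvinyl]-3,4-dimethoxy-2-(6-methoxy-1-tosylindol-3-yl)cyclobut-2-en-1-one, racemic | CO/C=C(/c1cn([Si](C(C)C)(C(C)C)C(C)C)c2ccc(OCc3ccccc3)cc12)C4(OC)C(OC)=C(c5cn(S(=O)(=O)c6ccc(C)cc6)c7cc(OC)ccc57)C4=O | intermediate
18 | (3Z,5Z)-5-(indole B)-3,4,6-trimethoxy-2-(indole A)hexa-1,3,5-trien-1-one (dienylketene) | O=C=C(c1cn(S(=O)(=O)c2ccc(C)cc2)c2cc(OC)ccc12)/C(OC)=C(OC)\C(c1cn([Si](C(C)C)(C(C)C)C(C)C)c2ccc(OCc3ccccc3)cc12)=C/OC | intermediate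
19 | 5-(indole B)-3,4,6-trimethoxy-2-(indole A)cyclohexa-2,4-dien-1-one, racemic at C6 | COC1C(=O)C(c2cn(S(=O)(=O)c3ccc(C)cc3)c3cc(OC)ccc23)=C(OC)C(OC)=C1c1cn([Si](C(C)C)(C(C)C)C(C)C)c2ccc(OCc3ccccc3)cc12 | intermediate
20 | 3-(5-benzyloxy-1-triisopropylsilylindol-3-yl)-2,4,5-trimethoxy-6-(6-methoxy-1-tosylindol-3-yl)phenol | Oc1c(-c2cn(S(=O)(=O)c3ccc(C)cc3)c4cc(OC)ccc24)c(OC)c(OC)c(-c5cn([Si](C(C)C)(C(C)C)C(C)C)c6ccc(OCc7ccccc7)cc56)c1OC | intermediate
21 | 3-[4-(5-benzyloxy-1-triisopropylsilylindol-3-yl)-2,3,5,6-tetramethoxyphenyl]-6-methoxy-1-tosylindole | COc1c(-c2cn(S(=O)(=O)c3ccc(C)cc3)c4cc(OC)ccc24)c(OC)c(OC)c(-c5cn([Si](C(C)C)(C(C)C)C(C)C)c6ccc(OCc7ccccc7)cc56)c1OC | intermediate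
22 | 3-[4-(5-benzyloxy-1H-indol-3-yl)-2,3,5,6-tetramethoxyphenyl]-6-methoxy-1-tosylindole | COc1c(-c2cn(S(=O)(=O)c3ccc(C)cc3)c4cc(OC)ccc24)c(OC)c(OC)c(-c5c[nH]c6ccc(OCc7ccccc7)cc56)c1OC | intermediate
23 | 5-benzyloxy-3-[2,3,5,6-tetramethoxy-4-(6-methoxy-1H-indol-3-yl)phenyl]-1H-indole | COc1ccc2c(-c3c(OC)c(OC)c(-c4c[nH]c5ccc(OCc6ccccc6)cc45)c(OC)c3OC)c[nH]c2c1 | intermediate
24 | 3-[2,3,5,6-tetramethoxy-4-(6-methoxy-1H-indol-3-yl)phenyl]-1H-indol-5-ol (CNP0234672.0), no stereocentre | COc1ccc2c(-c3c(OC)c(OC)c(-c4c[nH]c5ccc(O)cc45)c(OC)c3OC)c[nH]c2c1 | target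

Total step count: 11.
Longest linear sequence: 8 steps (1 → 3 → 6 → 7 → 17 → 20 → 21 → 23 → 24). The branch 8 → 9 → 12 → 14 → 17 and onward is equally long.

Steps most likely to fail

1. Step 7.
What may go wrong: the alpha-aryl alkenyllithium may invert at the metal-bearing carbon and then lose lithium methoxide by anti elimination. Part of the attack may fall on the vinylogous-ester carbonyl. The crowded tertiary alkoxide may be captured too slowly by methyl triflate.
Fallback, from 14 back to 21:
- A copper-catalysed Finkelstein-type exchange (CuI, N,N'-dimethylethylenediamine, NaI, dioxane, 110 °C) should convert 14 with retention into (Z)-5-benzyloxy-3-(1-iodo-2-methoxyvinyl)-1-(triisopropylsilyl)indole F1.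
- Iodine–magnesium exchange with iPrMgCl·LiCl (THF, −20 to 0 °C) gives 1-(5-benzyloxy-1-triisopropylsilylindol-3-yl)-2-methoxyvinylmagnesium chloride F2. Its more covalent carbon–metal bond resists both inversion and beta-elimination.
- Addition to 7 and a proton quench give the tertiary carbinol 4-[(Z)-1-(5-benzyloxy-1-triisopropylsilylindol-3-yl)-2-methoxyvinyl]-4-hydroxy-3-methoxy-2-(6-methoxy-1-tosylindol-3-yl)cyclobut-2-en-1-one F3.
- Thermolysis in degassed toluene gives the hydroquinone 2-(5-benzyloxy-1-triisopropylsilylindol-3-yl)-3,6-dimethoxy-5-(6-methoxy-1-tosylindol-3-yl)benzene-1,4-diol F4.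
- F4 is methylated at both hydroxyls without exposure to air (MeI, K2CO3, DMF) to give 21.

2. Step 6.
What may go wrong: the N-silylindol-3-yl group is itself a strong donor. Ionisation at the indolyl-bearing carbon may therefore compete with ionisation of the alpha-bromo ether, and HBr may be lost in the wrong direction. Ring bromination and N–Si cleavage by bromide would drain further material.
Fallback, from 8 back to 14. It uses a carbamate on nitrogen while bromine is installed, so that only the methoxy group steers the elimination: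
- Boc2O and cat. DMAP give tert-butyl 5-benzyloxy-3-formylindole-1-carboxylate F5.
- Ylide 11 gives tert-butyl 5-benzyloxy-3-(2-methoxyvinyl)indole-1-carboxylate F6.
- Br2 at −78 °C gives tert-butyl 5-benzyloxy-3-(1,2-dibromo-2-methoxyethyl)indole-1-carboxylate F7.
- iPr2NEt in the same flask converts F7 into tert-butyl (Z)-5-benzyloxy-3-(1-bromo-2-methoxyvinyl)indole-1-carboxylate F8.
- Mild methanolysis (K2CO3, MeOH, rt to 40 °C) frees (Z)-5-benzyloxy-3-(1-bromo-2-methoxyvinyl)-1H-indole F9.
- NaH and iPr3SiCl at 0 °C give 14.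

3. Step 8.
What may go wrong: the methoxy group on the alkene terminus points into the closing ring, and two bulky indolyl groups flank the reacting carbons. The 6π closure may therefore be slower than reclosure, dimerisation or adventitious trapping of the ketene.
Fallback, from 3 (through its Grignard reagent 5) back to 21. It gives up the ring expansion for two cross-couplings on a preformed arene:
- Quenching 5 with 2-isopropoxy-4,4,5,5-tetramethyl-1,3,2-dioxaborolane gives 6-methoxy-3-(pinacolboryl)-1-tosylindole F10.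
- Commercial 1,2,4,5-tetramethoxybenzene is dibrominated (Br2, CH2Cl2, 0 °C) to 1,4-dibromo-2,3,5,6-tetramethoxybenzene F11.
- F11, used in excess, undergoes a first Suzuki–Miyaura coupling with F10 (Pd(OAc)2, SPhos, K3PO4, dioxane, 90 °C) to give 3-(4-bromo-2,3,5,6-tetramethoxyphenyl)-6-methoxy-1-tosylindole F12.
- Commercial 5-benzyloxyindole is N-silylated (NaH, iPr3SiCl) to 5-benzyloxy-1-(triisopropylsilyl)indole F13.
- F13 is borylated at C3, its only unhindered C–H ([Ir(OMe)(cod)]2, 4,4'-di-tert-butyl-2,2'-bipyridine, B2pin2), to 5-benzyloxy-3-(pinacolboryl)-1-(triisopropylsilyl)indole F14.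
- A second coupling of F12 with F14 under the same conditions gives 21.

Further compounds
F1 | step 7 | (Z)-5-benzyloxy-3-(1-iodo-2-methoxyvinyl)-1-(triisopropylsilyl)indole | CO/C=C(I)/c1cn([Si](C(C)C)(C(C)C)C(C)C)c2ccc(OCc3ccccc3)cc12
F2 | step 7 | 1-(5-benzyloxy-1-triisopropylsilylindol-3-yl)-2-methoxyvinylmagnesium chloride, Mg cis to OMe | CO/C=C([Mg]Cl)/c1cn([Si](C(C)C)(C(C)C)C(C)C)c2ccc(OCc3ccccc3)cc12
F3 | step 7 | 4-[(Z)-1-(5-benzyloxy-1-triisopropylsilylindol-3-yl)-2-methoxyvinyl]-4-hydroxy-3-methoxy-2-(6-methoxy-1-tosylindol-3-yl)cyclobut-2-en-1-one, racemic | CO/C=C(/c1cn([Si](C(C)C)(C(C)C)C(C)C)c2ccc(OCc3ccccc3)cc12)C4(O)C(OC)=C(c5cn(S(=O)(=O)c6ccc(C)cc6)c7cc(OC)ccc57)C4=O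
F4 | step 7 | 2-(5-benzyloxy-1-triisopropylsilylindol-3-yl)-3,6-dimethoxy-5-(6-methoxy-1-tosylindol-3-yl)benzene-1,4-diol | Oc1c(-c2cn(S(=O)(=O)c3ccc(C)cc3)c4cc(OC)ccc24)c(OC)c(O)c(-c5cn([Si](C(C)C)(C(C)C)C(C)C)c6ccc(OCc7ccccc7)cc56)c1OC
F5 | step 6 | tert-butyl 5-benzyloxy-3-formylindole-1-carboxylate | O=Cc1cn(C(=O)OC(C)(C)C)c2ccc(OCc3ccccc3)cc12
F6 | step 6 | tert-butyl 5-benzyloxy-3-(2-methoxyvinyl)indole-1-carboxylate, E/Z mixture, E drawn | CO/C=C/c1cn(C(=O)OC(C)(C)C)c2ccc(OCc3ccccc3)cc12
F7 | step 6 | tert-butyl 5-benzyloxy-3-(1,2-dibromo-2-methoxyethyl)indole-1-carboxylate, mixture of racemic diastereomers | COC(Br)C(Br)c1cn(C(=O)OC(C)(C)C)c2ccc(OCc3ccccc3)cc12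
F8 | step 6 | tert-butyl (Z)-5-benzyloxy-3-(1-bromo-2-methoxyvinyl)indole-1-carboxylate | CO/C=C(Br)/c1cn(C(=O)OC(C)(C)C)c2ccc(OCc3ccccc3)cc12
F9 | step 6 | (Z)-5-benzyloxy-3-(1-bromo-2-methoxyvinyl)-1H-indole | CO/C=C(Br)/c1c[nH]c2ccc(OCc3ccccc3)cc12
F10 | step 8 | 6-methoxy-3-(pinacolboryl)-1-tosylindole | COc1ccc2c(B3OC(C)(C)C(C)(C)O3)cn(S(=O)(=O)c3ccc(C)cc3)c2c1
F11 | step 8 | 1,4-dibromo-2,3,5,6-tetramethoxybenzene | COc1c(Br)c(OC)c(OC)c(Br)c1OC
F12 | step 8 | 3-(4-bromo-2,3,5,6-tetramethoxyphenyl)-6-methoxy-1-tosylindole | COc1ccc2c(-c3c(OC)c(OC)c(Br)c(OC)c3OC)cn(S(=O)(=O)c3ccc(C)cc3)c2c1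
F13 | step 8 | 5-benzyloxy-1-(triisopropylsilyl)indole | CC(C)[Si](C(C)C)(C(C)C)n1ccc2cc(OCc3ccccc3)ccc12
F14 | step 8 | 5-benzyloxy-3-(pinacolboryl)-1-(triisopropylsilyl)indole | CC(C)[Si](C(C)C)(C(C)C)n1cc(B2OC(C)(C)C(C)(C)O2)c2cc(OCc3ccccc3)ccc12
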